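The whole plan rests on moving one bond. In the target, C1 is the atom that carries C2, C8 and C9. A cis-fused hydrindane in which C8 still sits on C9 therefore becomes the bicyclo[3.3.1]nonane by a single 1,2-shift of C8 from C9 to C1. The shift is started by oxidising C1 of the polyanion of carbinol 21 with a trivalent iodine reagent. In one operation it enlarges the cyclopentane C5–C6–C7–C8–C9 to ring B, bridges ring A, creates bridgehead C1 and unmasks the C9 ketone. Carbinol 21 is a 7a-hydroxyhydrindane-4,6-dione that already holds C5, C7 and C8, and it is built from a cyclopentanone by enolate chemistry.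

Key step: step 11

Numbering: the skeleton numbers of the target are used for all intermediates. Ring A = C1–C2–C3–C4–C5–C9 and ring B = C1–C8–C7–C6–C5–C9. C1 carries the acyl group, C5 and C7 carry prenyl, and C8 carries methyl and 4-methylpent-3-enyl (homoprenyl).

Stereochemical reading of the target: (1S,5S,7S,8R) with an (R) side chain. The C7 prenyl group is cis to C4 across ring B and trans to the C8 homoprenyl chain. Hydrindane 21 and trione 24 were checked centre by centre against this reading (C8 migrates with retention). They are consistent with it, and the acylating agent has to be the (R) antipode, so no structure needed to be changed.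

Assumption: (R)-2-methylbutanoic acid 28 is bought in enantiopure form.

Step 1
Reactants: 1 2-methylcyclopent-2-en-1-one; 2 vinylmagnesium bromide
Product: 4 (R)-trimethyl[(2-methyl-3-vinylcyclopent-1-en-1-yl)oxy]silane, via bromomagnesium enolate 3 (not isolated)
Conditions: CuBr·SMe2 (5 mol %), TADDOL-derived chiral phosphine–phosphite ligand (6 mol %, the antipode that gives the R product), 2-MeTHF, −78 °C, slow addition of 2; then Me3SiCl, Et3N, DMPU, −78 °C → rt
Reagents that add atoms: chlorotrimethylsilane, C[Si](C)(C)Cl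
Why: Copper-catalysed asymmetric conjugate addition of a Grignard reagent, a reaction class established for this α-methyl enone with alkyl, aryl and 2-propenyl reagents, should deliver vinyl to one face of C7 under control of the chiral ligand on monovalent copper, and O-silylation of the magnesium enolate preserves the C8=C9 enolate regiochemistry for step 3.

Step 2
Reactants: 5 5-bromo-2-methylpent-2-ene
Product: 6 5-iodo-2-methylpent-2-ene
Conditions: NaI, acetone, reflux
Reagents that add atoms: sodium iodide, [Na+].[I-]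
Why: Finkelstein halide exchange, driven by precipitation of NaBr, turns the sluggish primary bromide into the iodide needed for alkylation of a hindered enolate.

Step 3
Reactants: 4 (R)-trimethyl[(2-methyl-3-vinylcyclopent-1-en-1-yl)oxy]silane; 6 5-iodo-2-methylpent-2-ene
Product: 8 (2R,3R)-2-methyl-2-(4-methylpent-3-en-1-yl)-3-vinylcyclopentan-1-one, via lithium enolate 7 (not isolated)
Conditions: MeLi, THF, 0 °C; then DMPU, 6 (excess), −40 °C → rt
Reagents that add atoms: none
Why: Cleavage of the silyl enol ether with MeLi releases the tetrasubstituted lithium enolate regiospecifically, and its SN2 alkylation should take place on the ring face opposite to the C7 vinyl group, which sets quaternary C8 with homoprenyl trans and methyl cis to vinyl.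

Step 4
Reactants: 8 (2R,3R)-2-methyl-2-(4-methylpent-3-en-1-yl)-3-vinylcyclopentan-1-one
Product: 10 (2R,3R)-3-(2-hydroxyethyl)-2-methyl-2-(4-methylpent-3-en-1-yl)cyclopentan-1-one, via B-alkyl-9-BBN adduct 9 (not isolated)
Conditions: 9-BBN, THF, 0 °C → rt; then NaOH, H2O2, 0 °C
Reagents that add atoms: hydrogen peroxide, OO
Why: Brown hydroboration–oxidation with bulky 9-BBN is selective for the monosubstituted vinyl group over the trisubstituted alkene and places boron on the terminal carbon, and any ketone reduced on the way is restored in step 5.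

Step 5
Reactants: 10 (2R,3R)-3-(2-hydroxyethyl)-2-methyl-2-(4-methylpent-3-en-1-yl)cyclopentan-1-one
Product: 11 2-[(1R,2R)-2-methyl-2-(4-methylpent-3-en-1-yl)-3-oxocyclopentyl]acetaldehyde
Conditions: Dess–Martin periodinane, CH2Cl2, 0 °C → rt
Reagents that add atoms: none
Why: Dess–Martin oxidation converts the primary alcohol into the aldehyde under near-neutral conditions that leave the alkene, the ketone and both stereocentres untouched.

Step 6
Reactants: 11 2-[(1R,2R)-2-methyl-2-(4-methylpent-3-en-1-yl)-3-oxocyclopentyl]acetaldehyde; 12 isopropyltriphenylphosphonium iodide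
Product: 14 (2R,3R)-2-methyl-3-(3-methylbut-2-en-1-yl)-2-(4-methylpent-3-en-1-yl)cyclopentan-1-one, via isopropylidene ylide 13 (not isolated)
Conditions: 12, n-BuLi, THF, 0 °C; then 11, −78 → 0 °C
Reagents that add atoms: none
Why: Wittig olefination with the non-stabilised isopropylidene ylide is far faster at the aldehyde than at the ketone flanked by quaternary C8, and it completes the C7 prenyl group with an alkene that has no E/Z isomers.

Step 7
Reactants: 14 (2R,3R)-2-methyl-3-(3-methylbut-2-en-1-yl)-2-(4-methylpent-3-en-1-yl)cyclopentan-1-one; 15 1-acetyl-1H-benzotriazole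
Product: 16 (2R,3S)-5-acetyl-2-methyl-3-(3-methylbut-2-en-1-yl)-2-(4-methylpent-3-en-1-yl)cyclopentan-1-one (keto–enol mixture; C5 not fixed)
Conditions: MgBr2·OEt2, i-Pr2NEt, CH2Cl2, rt
Reagents that add atoms: none
Why: In this Claisen-type C-acylation by soft enolisation, C9 can enolise only towards C5 because C8 is quaternary, the magnesium chelate favours C- over O-acylation, and the excess amine takes up the acidic proton of the β-diketone formed.

Step 8
Reactants: 16 (2R,3S)-5-acetyl-2-methyl-3-(3-methylbut-2-en-1-yl)-2-(4-methylpent-3-en-1-yl)cyclopentan-1-one; 17 prenyl bromide (1-bromo-3-methylbut-2-ene)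
Product: 18 (2R,3S,5S)-5-acetyl-2-methyl-3,5-bis(3-methylbut-2-en-1-yl)-2-(4-methylpent-3-en-1-yl)cyclopentan-1-one
Conditions: K2CO3, acetone, 45 °C
Reagents that add atoms: none
Why: In this C-alkylation of a 2-acylcyclopentanone enolate with an allylic bromide, the electrophile should reach planar C5 from the ring face opposite to the C7 prenyl group and the pseudoaxial C8 methyl group, which share the other face, so the new prenyl group ends up trans and the acetyl carbon C4 cis to the C7 prenyl group.

Step 9
Reactants: 18 (2R,3S,5S)-5-acetyl-2-methyl-3,5-bis(3-methylbut-2-en-1-yl)-2-(4-methylpent-3-en-1-yl)cyclopentan-1-one; 15 1-acetyl-1H-benzotriazole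
Product: 19 1-[(1S,3R,4S)-3-methyl-1,4-bis(3-methylbut-2-en-1-yl)-3-(4-methylpent-3-en-1-yl)-2-oxocyclopentyl]butane-1,3-dione
Conditions: MgBr2·OEt2, i-Pr2NEt, CH2Cl2, rt
Reagents that add atoms: none
Why: The same soft-enolisation Claisen acylation is used because the only acidic protons of 18 are those of the acetyl methyl group C3, and because no alkoxide or hydroxide is present that could cleave the non-enolisable C9/C4 diketone by a retro-Claisen reaction.

Step 10
Reactants: 19 1-[(1S,3R,4S)-3-methyl-1,4-bis(3-methylbut-2-en-1-yl)-3-(4-methylpent-3-en-1-yl)-2-oxocyclopentyl]butane-1,3-dione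
Product: 21 (1R,2S,3aR,7aR)-7a-hydroxy-1-methyl-2,3a-bis(3-methylbut-2-en-1-yl)-1-(4-methylpent-3-en-1-yl)tetrahydro-1H-indene-4,6(5H,7H)-dione (cis-fused; C8 bonded to C9), via dilithium dianion 20 (not isolated)
Conditions: LiN(i-Pr)2 (2.5 equiv), THF, −78 → −20 °C; AcOH, −78 °C
Reagents that add atoms: none
Why: In this dianion aldol reaction the terminal and most basic carbon C1 of the 1,3-diketone dianion adds to the non-enolisable C9 ketone in a 6-exo-trig closure, and the short C5–C4–C3–C2 tether lets C1 reach only the carbonyl face syn to C4, which sets C9 with a cis ring fusion.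

Step 11
Reactants: 21 (1R,2S,3aR,7aR)-7a-hydroxy-1-methyl-2,3a-bis(3-methylbut-2-en-1-yl)-1-(4-methylpent-3-en-1-yl)tetrahydro-1H-indene-4,6(5H,7H)-dione
Product: 24 (1R,5S,7S,8R)-4-hydroxy-8-methyl-5,7-bis(3-methylbut-2-en-1-yl)-8-(4-methylpent-3-en-1-yl)bicyclo[3.3.1]non-3-ene-2,9-dione (enol of the 2,4,9-trione; C1–H), via trilithium salt 22 (not isolated), via C1-iodanyl dilithium salt 23 (not isolated)
Conditions: LiN(i-Pr)2 (3.5 equiv), THF, −78 → 0 °C; PhI(OAc)2 (1.2 equiv), −78 → 0 °C; 1 M HCl
Reagents that add atoms: none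
Why: Three equivalents of amide base remove the C9–OH, C3–H and C1–H protons, and the terminal carbon C1 of the resulting diketone dianion, its most nucleophilic site, displaces acetate from PhI(OAc)2 along the pseudoaxial trajectory on the face syn to the C9 oxide to give 23. In 23 the C1–I bond is antiperiplanar to C9–C8, so the C9 alkoxide collapses to the ketone while C8 moves to C1 and iodobenzene leaves, which forms C1–C8 and breaks C8–C9. The closest known reaction types are the semipinacol shift onto α-halo or α-iodanyl ketones and the ring expansion of fused diketo carbinols to bicyclo[3.3.1]nonane-2,4,9-triones with trivalent iodine reagents. Ring B (C1–C8–C7–C6–C5–C9) is closed not by a cyclisation but by one-carbon enlargement of the cyclopentane through the 1,2-shift, which bridges ring A at the same time. The new stereocentre C1 is fixed by inversion at C1 relative to iodine and by the bridged geometry, which allows a single configuration once C5 is set, while C8 migrates with retention and C5 and C7 are not touched. The step needs oxidation at C1 rather than C3, which dianion reactivity secures, and migration of C8 rather than C5, which the alignment secures because C9–C5 is gauche to C1–I and the syn oxide cannot close an epoxide.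

Step 12
Reactants: 24 (1R,5S,7S,8R)-4-hydroxy-8-methyl-5,7-bis(3-methylbut-2-en-1-yl)-8-(4-methylpent-3-en-1-yl)bicyclo[3.3.1]non-3-ene-2,9-dione
Product: 25 (1R,5S,7S,8R)-4-methoxy-8-methyl-5,7-bis(3-methylbut-2-en-1-yl)-8-(4-methylpent-3-en-1-yl)bicyclo[3.3.1]non-3-ene-2,9-dione
Conditions: Me2SO4, K2CO3, acetone, rt; chromatographic separation of the O-methyl regioisomers
Reagents that add atoms: dimethyl sulfate, COS(=O)(=O)OC
Why: O-alkylation of the potassium diketonate with a hard methylating agent gives the vinylogous esters without a claimed bias; the C4-methoxy isomer, whose C1–H lies between the C2 and C9 carbonyl groups as bridgehead metalation requires, is separated, and the C2-methoxy isomer is returned to 24 under the conditions of step 16.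

Step 13
Reactants: 25 (1R,5S,7S,8R)-4-methoxy-8-methyl-5,7-bis(3-methylbut-2-en-1-yl)-8-(4-methylpent-3-en-1-yl)bicyclo[3.3.1]non-3-ene-2,9-dione
Product: 27 (1S,5S,7S,8R)-4-methoxy-8-methyl-5,7-bis(3-methylbut-2-en-1-yl)-8-(4-methylpent-3-en-1-yl)-3-(trimethylsilyl)bicyclo[3.3.1]non-3-ene-2,9-dione, via C3-lithio vinylogous ester 26 (not isolated)
Conditions: LiN(i-Pr)2, Me3SiCl (present during deprotonation), THF, −78 °C
Reagents that add atoms: chlorotrimethylsilane, C[Si](C)(C)Cl
Why: In this vinylic lithiation–silylation the C3–H between the carbonyl and the methoxy-bearing carbon is the kinetically most acidic site, the C1–H being shielded by quaternary C8, and trapping in situ blocks C3 for the next step.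

Step 14
Reactants: 28 (R)-2-methylbutanoic acid
Product: 29 (R)-2-methylbutanoyl chloride
Conditions: (COCl)2, DMF (cat.), CH2Cl2, 0 °C → rt; volatiles removed, used at once
Reagents that add atoms: oxalyl chloride, O=C(Cl)C(=O)Cl
Why: Acid chloride formation through the Vilsmeier-type chloroiminium catalyst runs at or below room temperature without base, so the α-stereocentre should not enolise.

Step 15
Reactants: 27 (1S,5S,7S,8R)-4-methoxy-8-methyl-5,7-bis(3-methylbut-2-en-1-yl)-8-(4-methylpent-3-en-1-yl)-3-(trimethylsilyl)bicyclo[3.3.1]non-3-ene-2,9-dione; 29 (R)-2-methylbutanoyl chloride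
Product: 31 (1R,5S,7S,8R)-4-methoxy-8-methyl-1-[(2R)-2-methylbutanoyl]-5,7-bis(3-methylbut-2-en-1-yl)-8-(4-methylpent-3-en-1-yl)-3-(trimethylsilyl)bicyclo[3.3.1]non-3-ene-2,9-dione, via C1-lithio bridgehead species 30 (not isolated)
Conditions: lithium 2,2,6,6-tetramethylpiperidide (slight excess), THF, −78 → −40 °C; 29 (excess), −78 °C
Reagents that add atoms: none
Why: In this bridgehead lithiation–acylation, with C3 blocked, the hindered amide removes the C1–H acidified by the flanking C2 and C9 carbonyl groups, the pyramidal bridgehead carbanion cannot invert, and acyl substitution on 29 at low temperature should give the C1 ketone with the ring configuration and the (R) side-chain centre retained.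

Step 16
Reactants: 31 (1R,5S,7S,8R)-4-methoxy-8-methyl-1-[(2R)-2-methylbutanoyl]-5,7-bis(3-methylbut-2-en-1-yl)-8-(4-methylpent-3-en-1-yl)-3-(trimethylsilyl)bicyclo[3.3.1]non-3-ene-2,9-dione
Product: 33 (1S,5S,7S,8R)-4-hydroxy-8-methyl-1-[(2R)-2-methylbutanoyl]-5,7-bis(3-methylbut-2-en-1-yl)-8-(4-methylpent-3-en-1-yl)bicyclo[3.3.1]non-3-ene-2,9-dione (CNP0268336.1), via lithium C3-silyl diketonate 32 (not isolated)
Conditions: LiCl, DMSO, 120 °C, short reaction time; 1 M HCl work-up
Reagents that add atoms: none
Why: Krapcho-type SN2 attack of chloride on the O-methyl group frees the lithium diketonate, whose C3 silyl group is then lost through the facile carbon-to-oxygen silyl shift of C-silylated 1,3-diketones and hydrolysis at work-up, under conditions too weakly basic to enolise the hindered side-chain ketone.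

Compound list
1 | 2-methylcyclopent-2-en-1-one | CC1=CCCC1=O | starting material
2 | vinylmagnesium bromide | C=C[Mg]Br | starting material
3 | bromomagnesium (R)-2-methyl-3-vinylcyclopent-1-en-1-olate | CC1=C(O[Mg]Br)CC[C@@H]1C=C | intermediate
4 | (R)-trimethyl[(2-methyl-3-vinylcyclopent-1-en-1-yl)oxy]silane | CC1=C(O[Si](C)(C)C)CC[C@@H]1C=C | intermediate
5 | 5-bromo-2-methylpent-2-ene | CC(C)=CCCBr | starting material
6 | 5-iodo-2-methylpent-2-ene | CC(C)=CCCI | intermediate
7 | lithium (R)-2-methyl-3-vinylcyclopent-1-en-1-olate | CC1=C(O[Li])CC[C@@H]1C=C | intermediate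
8 | (2R,3R)-2-methyl-2-(4-methylpent-3-en-1-yl)-3-vinylcyclopentan-1-one | O=C1CC[C@H](C=C)[C@@]1(C)CCC=C(C)C | intermediate
9 | B-alkyl-9-BBN adduct of 8 (boron on the terminal carbon of the former vinyl group) | O=C1CC[C@H](CCB2C3CCCC2CCC3)[C@@]1(C)CCC=C(C)C | intermediate
10 | (2R,3R)-3-(2-hydroxyethyl)-2-methyl-2-(4-methylpent-3-en-1-yl)cyclopentan-1-one | O=C1CC[C@H](CCO)[C@@]1(C)CCC=C(C)C | intermediate
11 | 2-[(1R,2R)-2-methyl-2-(4-methylpent-3-en-1-yl)-3-oxocyclopentyl]acetaldehyde | O=C1CC[C@H](CC=O)[C@@]1(C)CCC=C(C)C | intermediate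
12 | isopropyltriphenylphosphonium iodide | CC(C)[P+](c1ccccc1)(c1ccccc1)c1ccccc1.[I-] | starting material
13 | isopropylidenetriphenylphosphorane | CC(C)=P(c1ccccc1)(c1ccccc1)c1ccccc1 | intermediate
14 | (2R,3R)-2-methyl-3-(3-methylbut-2-en-1-yl)-2-(4-methylpent-3-en-1-yl)cyclopentan-1-one | O=C1CC[C@H](CC=C(C)C)[C@@]1(C)CCC=C(C)C | intermediate
15 | 1-acetyl-1H-benzotriazole | CC(=O)n1nnc2ccccc12 | starting material
16 | (2R,3S)-5-acetyl-2-methyl-3-(3-methylbut-2-en-1-yl)-2-(4-methylpent-3-en-1-yl)cyclopentan-1-one (C5 not fixed) | O=C1C(C(C)=O)C[C@H](CC=C(C)C)[C@@]1(C)CCC=C(C)C | intermediate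
17 | prenyl bromide | BrCC=C(C)C | starting material
18 | (2R,3S,5S)-5-acetyl-2-methyl-3,5-bis(3-methylbut-2-en-1-yl)-2-(4-methylpent-3-en-1-yl)cyclopentan-1-one | O=C1[C@](CC=C(C)C)(C(C)=O)C[C@H](CC=C(C)C)[C@@]1(C)CCC=C(C)C | intermediate
19 | 1-[(1S,3R,4S)-3-methyl-1,4-bis(3-methylbut-2-en-1-yl)-3-(4-methylpent-3-en-1-yl)-2-oxocyclopentyl]butane-1,3-dione | O=C1[C@](CC=C(C)C)(C(=O)CC(C)=O)C[C@H](CC=C(C)C)[C@@]1(C)CCC=C(C)C | intermediate
20 | dilithium C1,C3-dianion (bis-enolate) of 19 | O=C1[C@](CC=C(C)C)(C([O-])=CC([O-])=C)C[C@H](CC=C(C)C)[C@@]1(C)CCC=C(C)C.[Li+].[Li+] | intermediate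
21 | (1R,2S,3aR,7aR)-7a-hydroxy-1-methyl-2,3a-bis(3-methylbut-2-en-1-yl)-1-(4-methylpent-3-en-1-yl)tetrahydro-1H-indene-4,6(5H,7H)-dione | O[C@@]12CC(=O)CC(=O)[C@]1(CC=C(C)C)C[C@H](CC=C(C)C)[C@@]2(C)CCC=C(C)C | intermediate
22 | trilithium salt of 21 (C9 alkoxide and C1,C3 bis-enolate) | [Li+].[Li+].[Li+].[O-][C@@]12C=C([O-])C=C([O-])[C@]1(CC=C(C)C)C[C@H](CC=C(C)C)[C@@]2(C)CCC=C(C)C | intermediate
23 | dilithium salt of the C1-[acetoxy(phenyl)iodanyl] derivative of 21 (iodine syn to the C9 oxide, anti to C8) | [Li+].[Li+].[O-][C@@]12[C@@H](I(OC(C)=O)c3ccccc3)C(=O)C=C([O-])[C@]1(CC=C(C)C)C[C@H](CC=C(C)C)[C@@]2(C)CCC=C(C)C | intermediate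
24 | (1R,5S,7S,8R)-4-hydroxy-8-methyl-5,7-bis(3-methylbut-2-en-1-yl)-8-(4-methylpent-3-en-1-yl)bicyclo[3.3.1]non-3-ene-2,9-dione | [C@H]12C(=O)C=C(O)[C@](CC=C(C)C)(C[C@H](CC=C(C)C)[C@@]1(C)CCC=C(C)C)C2=O | intermediate
25 | (1R,5S,7S,8R)-4-methoxy-8-methyl-5,7-bis(3-methylbut-2-en-1-yl)-8-(4-methylpent-3-en-1-yl)bicyclo[3.3.1]non-3-ene-2,9-dione | [C@H]12C(=O)C=C(OC)[C@](CC=C(C)C)(C[C@H](CC=C(C)C)[C@@]1(C)CCC=C(C)C)C2=O | intermediate
26 | C3-lithio derivative of 25 | [C@H]12C(=O)C([Li])=C(OC)[C@](CC=C(C)C)(C[C@H](CC=C(C)C)[C@@]1(C)CCC=C(C)C)C2=O | intermediate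
27 | (1S,5S,7S,8R)-4-methoxy-8-methyl-5,7-bis(3-methylbut-2-en-1-yl)-8-(4-methylpent-3-en-1-yl)-3-(trimethylsilyl)bicyclo[3.3.1]non-3-ene-2,9-dione | [C@H]12C(=O)C([Si](C)(C)C)=C(OC)[C@](CC=C(C)C)(C[C@H](CC=C(C)C)[C@@]1(C)CCC=C(C)C)C2=O | intermediate
28 | (R)-2-methylbutanoic acid | CC[C@@H](C)C(=O)O | starting material
29 | (R)-2-methylbutanoyl chloride | CC[C@@H](C)C(=O)Cl | intermediate
30 | C1-lithio derivative of 27 | [Li][C@]12C(=O)C([Si](C)(C)C)=C(OC)[C@](CC=C(C)C)(C[C@H](CC=C(C)C)[C@@]1(C)CCC=C(C)C)C2=O | intermediate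
31 | (1R,5S,7S,8R)-4-methoxy-8-methyl-1-[(2R)-2-methylbutanoyl]-5,7-bis(3-methylbut-2-en-1-yl)-8-(4-methylpent-3-en-1-yl)-3-(trimethylsilyl)bicyclo[3.3.1]non-3-ene-2,9-dione | CC[C@@H](C)C(=O)[C@]12C(=O)C([Si](C)(C)C)=C(OC)[C@](CC=C(C)C)(C[C@H](CC=C(C)C)[C@@]1(C)CCC=C(C)C)C2=O | intermediate
32 | lithium diketonate of the O-demethylated, still C3-silylated 31 | CC[C@@H](C)C(=O)[C@]12C(=O)C([Si](C)(C)C)=C([O-])[C@](CC=C(C)C)(C[C@H](CC=C(C)C)[C@@]1(C)CCC=C(C)C)C2=O.[Li+] | intermediate
33 | (1S,5S,7S,8R)-4-hydroxy-8-methyl-1-[(2R)-2-methylbutanoyl]-5,7-bis(3-methylbut-2-en-1-yl)-8-(4-methylpent-3-en-1-yl)bicyclo[3.3.1]non-3-ene-2,9-dione | CC[C@@H](C)C(=O)[C@]12C(=O)C=C(O)[C@](CC=C(C)C)(C[C@H](CC=C(C)C)[C@@]1(C)CCC=C(C)C)C2=O | target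

Total step count: 16.
Longest linear sequence: 14 (steps 1, 3 to 13, 15 and 16). Steps 2 and 14 are one-step side branches.

Steps most likely to fail

1. Step 11 (key step).
- What may go wrong: the iodine reagent may be consumed at C3 or by the amine. The alkoxide may reopen the ring by retro-aldol cleavage before migration. The ring bond C9–C5 may shift if the C1–I bond is not held pseudoaxial.
- Fallback, from 21 back to 24: oxidation and migration are separated. The trilithium salt 22 is quenched at −78 °C with N-bromosuccinimide, and the C1-bromo carbinol F1 is isolated. Its C1 centre can equilibrate by enolisation to the isomer with bromine anti to C8. Bromide abstraction with Ag2CO3 in CH2Cl2 then starts the classical semipinacol shift of an α-halo ketone next to a tertiary carbinol and gives 24.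

2. Step 1.
- What may go wrong: an sp2 Grignard reagent can transfer without the chiral copper complex, so poor facial selectivity and competing 1,2-addition are the likely failures. A moderate enantiomeric purity is not fatal, because after step 15 the minor antipode of the core is a diastereomer of 31 and can be separated.
- Fallback, from 1 back to 14: the nucleophile class is changed to a primary alkyl Grignard reagent, for which this conjugate addition is best documented.
- 3-Methylbut-3-en-1-ylmagnesium bromide F2 is made from commercial 4-bromo-2-methylbut-1-ene and magnesium. It is added to 1 with Cu(OTf)2 and a chiral hydroxyalkyl imidazolinium carbene precursor in Et2O, and the enolate is trapped with Me3SiCl to give (S)-trimethyl{[2-methyl-3-(3-methylbut-3-en-1-yl)cyclopent-1-en-1-yl]oxy}silane F3.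
- MeLi and then 6, as in step 3, give (2R,3S)-2-methyl-3-(3-methylbut-3-en-1-yl)-2-(4-methylpent-3-en-1-yl)cyclopentan-1-one F4.
- Hydrogen-atom-transfer isomerisation of the 1,1-disubstituted alkene with chloro[N,N'-bis(3,5-di-tert-butylsalicylidene)cyclohexane-1,2-diaminato]cobalt and PhSiH3 in benzene moves the double bond into the trisubstituted position and gives 14. Any unconverted terminal isomer is removed on AgNO3-impregnated silica. Steps 4 to 6 are then not needed.

3. Step 15.
- What may go wrong: attack of the hindered bridgehead carbanion on the branched acid chloride may be slow. Deprotonation of 29 to the ketene could then compete, which would lower conversion and erode the side-chain configuration.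
- Fallback, from 27 and 28 back to 31: the strongly basic lithium species is replaced by a magnesium reagent and the acyl transfer by addition and oxidation.
- Compound 27 is lithiated as in step 15 and quenched with I2 to give the C1 bridgehead iodide F5.
- Acid 28 is reduced with LiAlH4 to (R)-2-methylbutan-1-ol F6, which is oxidised with TEMPO, KBr and NaOCl to (R)-2-methylbutanal F7.
- Iodine–magnesium exchange of F5 with i-PrMgCl in THF at −78 °C and addition of F7 give the C1 carbinol F8 as a mixture at the carbinol carbon. Dess–Martin oxidation then converges this mixture on 31.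

Further compounds
F1 | step 11 | C1-bromo derivative of 21 (bromine syn to the C9 hydroxyl, anti to C8) | O[C@@]12[C@@H](Br)C(=O)CC(=O)[C@]1(CC=C(C)C)C[C@H](CC=C(C)C)[C@@]2(C)CCC=C(C)C
F2 | step 1 | 3-methylbut-3-en-1-ylmagnesium bromide | C=C(C)CC[Mg]Br
F3 | step 1 | (S)-trimethyl{[2-methyl-3-(3-methylbut-3-en-1-yl)cyclopent-1-en-1-yl]oxy}silane | CC1=C(O[Si](C)(C)C)CC[C@@H]1CCC(C)=C
F4 | step 1 | (2R,3S)-2-methyl-3-(3-methylbut-3-en-1-yl)-2-(4-methylpent-3-en-1-yl)cyclopentan-1-one | O=C1CC[C@H](CCC(C)=C)[C@@]1(C)CCC=C(C)C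
F5 | step 15 | C1-iodo derivative of 27 | I[C@]12C(=O)C([Si](C)(C)C)=C(OC)[C@](CC=C(C)C)(C[C@H](CC=C(C)C)[C@@]1(C)CCC=C(C)C)C2=O
F6 | step 15 | (R)-2-methylbutan-1-ol | CC[C@@H](C)CO
F7 | step 15 | (R)-2-methylbutanal | CC[C@@H](C)C=O
F8 | step 15 | C1-[(2R)-1-hydroxy-2-methylbutyl] derivative of 27 (carbinol carbon not fixed) | CC[C@@H](C)C(O)[C@]12C(=O)C([Si](C)(C)C)=C(OC)[C@](CC=C(C)C)(C[C@H](CC=C(C)C)[C@@]1(C)CCC=C(C)C)C2=O
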